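**Retrosynthetic overview**

- The target is the 2-phenylethyl ester of the unbranched C28 acid; it has no stereocentre, and its only ring is the phenyl ring that arrives with 2-phenylethanol.
- Feature the plan rests on: C1–C6 of the acyl chain (ester carbonyl C1 and the methylenes C2–C6) are the six ring carbons of cyclohexanone, and C7–C28 are the 22 carbons of docosanoic acid.
- Disconnections: the C7 methylene comes from a C7 ketone (tosylhydrazone reduction). The ester O–C1 bond comes from retro-Claisen opening of 2-docosanoylcyclohexanone by 2-phenylethanol, which cuts the ring bond between the future C1 and C6. The C6–C7 bond comes from C-acylation of cyclohexanone morpholine enamine with docosanoyl chloride.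
- Ring order: no ring is formed at any stage; the purchased cyclohexanone ring is carried through step 3 and opened in step 4.

Key step: step 3

Remark: the target is achiral; the stereocentres that appear in 7 and 11 are racemic and are erased in the following operations.

**Route**

Step 1
Reactants: 1 cyclohexanone; 2 morpholine
Product: 3 4-(cyclohex-1-en-1-yl)morpholine
Conditions: morpholine (1.2 equiv), TsOH·H2O (cat.), toluene, reflux, Dean–Stark; distillation under reduced pressure
Reagents that add atoms: none
Why: Acid-catalysed enamine condensation of a ketone with a secondary amine is driven to completion by azeotropic removal of water, and the product should be purified by distillation.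

Step 2
Reactants: 4 docosanoic acid
Product: 5 docosanoyl chloride
Conditions: SOCl2 (3 equiv), DMF (cat.), toluene, 70 °C; evaporation with toluene
Reagents that add atoms: thionyl chloride, O=S(Cl)Cl
Why: Acid chloride formation with thionyl chloride under DMF (Vilsmeier-type) catalysis is standard for saturated fatty acids, and the by-products are gases that leave on evaporation.

Step 3
Reactants: 3 4-(cyclohex-1-en-1-yl)morpholine; 5 docosanoyl chloride
Product: 7 2-docosanoylcyclohexan-1-one, via C-acylated enamine 6 (not isolated)
Conditions: 3 (1.1 equiv), Et3N (1.1 equiv), dry CHCl3, 0 to 35 °C; then 10% aq. HCl, reflux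
Reagents that add atoms: water, O
Why: Stork enamine acylation: the nucleophilic β-carbon of 3 adds to the carbonyl of 5 and chloride is expelled, which forms the C6–C7 bond of the target chain; Et3N removes the proton from the C-acyl iminium salt to leave the vinylogous amide 6, which aqueous HCl hydrolyses to the 1,3-diketone 7. The closest known reaction type is the acylation of cyclohexanone morpholine enamine by long-chain fatty acid chlorides used for six-carbon chain extension of fatty acids. No ring is closed. The new stereocentre at ring C2 is formed racemic and uncontrolled, it equilibrates through the enol and becomes the C6 methylene in step 4. The step needs C- over N-acylation and a single acylation: an N-acylammonium ion forms reversibly and only passes its acyl group on to carbon (any ketene formed by Et3N should give the same product through its [2+2] adduct, which ring-opens), and 6, with its nitrogen lone pair delocalised into the new carbonyl group, is too weak a nucleophile to be acylated again.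

Step 4
Reactants: 7 2-docosanoylcyclohexan-1-one; 8 2-phenylethanol
Product: 9 2-phenylethyl 7-oxooctacosanoate
Conditions: NaOCH2CH2Ph (0.15 equiv, from NaH), anhydrous 2-phenylethanol (6 equiv), toluene, 100 °C; AcOH quench; excess alcohol removed by trituration with cold MeOH
Reagents that add atoms: none
Why: Retro-Claisen reaction (alkoxide-catalysed alcoholysis of a 1,3-diketone): phenethoxide adds to the ring carbonyl, the more electrophilic ketone because addition relieves the torsional strain of the sp2 ring carbon, and the adduct breaks the ring C1–C2 bond to give the enolate of the chain ketone, which the alcohol protonates with regeneration of the alkoxide; the base is kept substoichiometric because a full equivalent would only hold 7 as its unreactive diketonate.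

Step 5
Reactants: 9 2-phenylethyl 7-oxooctacosanoate
Product: 10 2-phenylethyl 7-(tosylhydrazinylidene)octacosanoate (E/Z mixture)
Conditions: TsNHNH2 (1.1 equiv), AcOH (cat.), THF, 4 Å MS, 50 °C
Reagents that add atoms: p-toluenesulfonohydrazide, Cc1ccc(cc1)S(=O)(=O)NN
Why: Hydrazone condensation of an unhindered dialkyl ketone with tosylhydrazide is fast under mild acid catalysis, and the ester should be untouched without alcohol solvent, strong acid or strong base.

Step 6
Reactants: 10 2-phenylethyl 7-(tosylhydrazinylidene)octacosanoate
Product: 12 2-phenylethyl octacosanoate, via N-boryl tosylhydrazine 11 (not isolated)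
Conditions: catecholborane (1.3 equiv), CHCl3, 0 °C to rt; then NaOAc·3H2O (3 equiv), reflux
Reagents that add atoms: none
Why: Tosylhydrazone reduction with catecholborane: hydride is delivered to the C=N carbon to give 11, acetate then attacks boron and expels p-toluenesulfinate to leave a monoalkyl diazene that loses N2 and gives the C7 methylene; catecholborane does not reduce esters under these conditions, and the racemic stereocentre of 11 disappears with the diazene.

**Compound list**

1 | cyclohexanone | O=C1CCCCC1 | starting material
2 | morpholine | C1COCCN1 | starting material
3 | 4-(cyclohex-1-en-1-yl)morpholine | C1CCC(=CC1)N1CCOCC1 | intermediate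
4 | docosanoic acid | CCCCCCCCCCCCCCCCCCCCCC(=O)O | starting material
5 | docosanoyl chloride | CCCCCCCCCCCCCCCCCCCCCC(=O)Cl | intermediate
6 | 1-[2-(morpholin-4-yl)cyclohex-1-en-1-yl]docosan-1-one | CCCCCCCCCCCCCCCCCCCCCC(=O)C1=C(CCCC1)N1CCOCC1 | intermediate (not isolated)
7 | 2-docosanoylcyclohexan-1-one (racemic, largely enolised) | CCCCCCCCCCCCCCCCCCCCCC(=O)C1CCCCC1=O | intermediate
8 | 2-phenylethanol | OCCc1ccccc1 | starting material
9 | 2-phenylethyl 7-oxooctacosanoate | CCCCCCCCCCCCCCCCCCCCCC(=O)CCCCCC(=O)OCCc1ccccc1 | intermediate
10 | 2-phenylethyl 7-[2-(4-methylbenzenesulfonyl)hydrazinylidene]octacosanoate (E/Z mixture) | CCCCCCCCCCCCCCCCCCCCCC(=NNS(=O)(=O)c1ccc(C)cc1)CCCCCC(=O)OCCc1ccccc1 | intermediate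
11 | 2-phenylethyl 7-[1-(1,3,2-benzodioxaborol-2-yl)-2-(4-methylbenzenesulfonyl)hydrazinyl]octacosanoate (racemic) | CCCCCCCCCCCCCCCCCCCCCC(CCCCCC(=O)OCCc1ccccc1)N(NS(=O)(=O)c1ccc(C)cc1)B1Oc2ccccc2O1 | intermediate (not isolated)
12 | 2-phenylethyl octacosanoate (phenylethyl n-octacosanoate) | CCCCCCCCCCCCCCCCCCCCCCCCCCCC(=O)OCCc1ccccc1 | target

**Step count**

Total steps: 6. Longest linear sequence: 5 steps (steps 1, 3, 4, 5, 6; the branch through step 2 is equally long).

**Steps most likely to fail**

Step 4. The alkoxide may add to the chain carbonyl instead of the ring carbonyl, which would expel cyclohexanone and shorten the ester to C22. Conversion is also capped by the portion of 7 held as diketonate, and traces of water would consume the catalytic base as carboxylate. The fallback sets out from 7 and makes the cleavage irreversible. Aqueous KOH in ethanol at reflux, followed by acidification, should open the ring to 7-oxooctacosanoic acid F1. Wolff–Kishner reduction in the Huang-Minlon manner (N2H4·H2O, KOH, diethylene glycol, 130 then 200 °C) should give octacosanoic acid F2. Fischer esterification with 8 (TsOH·H2O cat., toluene, Dean–Stark) then rejoins the route at 12, and steps 5 and 6 are not needed.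

Step 3. Et3N may dehydrochlorinate the acid chloride to a ketene that dimerises, the waxy acid chloride may C-acylate incompletely, or the vinylogous amide may hydrolyse sluggishly. The fallback keeps the same C6–C7 bond but changes both partners. It sets out from 5, which with 1H-benzotriazole and Et3N in CH2Cl2 should give 1-(1H-benzotriazol-1-yl)docosan-1-one F3. Soft enolisation of cyclohexanone 1 with MgBr2·OEt2 and i-Pr2NEt in CH2Cl2 at room temperature, and C-acylation of the magnesium enolate by F3, should deliver the diketone and rejoin the route at 7.

Step 6. Hydride delivery to the C=N bond may be incomplete, the tosylhydrazone may revert to the ketone, or base-induced Bamford–Stevens-type elimination may give alkenes during the acetate stage. The fallback sets out from 9. 1,2-Ethanedithiol with BF3·OEt2 in CH2Cl2 should give 2-phenylethyl 6-(2-henicosyl-1,3-dithiolan-2-yl)hexanoate F4. Desulfurisation with neutral-washed Raney Ni in THF–EtOH at reflux should remove the dithiolane and rejoin the route at 12.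

**Further compounds**

F1 | step 4 | 7-oxooctacosanoic acid | CCCCCCCCCCCCCCCCCCCCCC(=O)CCCCCC(=O)O
F2 | step 4 | octacosanoic acid | CCCCCCCCCCCCCCCCCCCCCCCCCCCC(=O)O
F3 | step 3 | 1-(1H-benzotriazol-1-yl)docosan-1-one | CCCCCCCCCCCCCCCCCCCCCC(=O)n1nnc2ccccc12
F4 | step 6 | 2-phenylethyl 6-(2-henicosyl-1,3-dithiolan-2-yl)hexanoate | CCCCCCCCCCCCCCCCCCCCCC1(CCCCCC(=O)OCCc2ccccc2)SCCS1
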